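Time in this flask runs through two resistances in series, as in a two-stage process with a supply lag: gas must cross into solution as partner, and partner must then meet left-handed substrate to give left-handed product.

| setting | zeta | gamma | flask |
|---|---|---|---|
| left-handed substrate | 20 mM | 13 mM | 20 mM |
| right-handed substrate | 20 mM | 13 mM | 20 mM |
| gas | 5.1 mM (held) | 5.1 mM (held) | 5.1 mM (held) |
| remark | the very flask that is asked about, followed so far | run made earlier |  |
| time |  |  | 1.0 h |

| run | time / min | left-handed product / % | left-handed substrate / % |
|---|---|---|---|
| zeta | 3.00 | 0.3 | 47.6 |
| zeta | 8.00 | 1.7 | 45.5 |
| zeta | 15.0 | 4.7 | 42.6 |
| zeta | 25.0 | 8.6 | 38.7 |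
| gamma | 15.0 | 5.5 | 42.1 |
| gamma | 30.0 | 13.2 | 34.8 |
| gamma | 50.0 | 22.2 | 27.2 |
| gamma | 60.0 | 26.1 | 23.9 |

(standard deviation of a reading: 0.3 percentage points)

- partner is single-handed; left-handed substrate and right-handed substrate are mirror images of each other, charged as a racemate, each of them at the stated concentration
- at the start none of the gas is in solution
- partner is what gas becomes in solution
- the handed part of partner does not stay in what it makes, so the products of the two hands are mirror images too

- how much left-handed product there is at 1.0 h, in percent of the left-handed substrate and right-handed substrate together charged
- concentration of partner in solution at 30 min, in percent of saturation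
- the change that raises the amount of left-handed product at 1.0 h, in percent of the left-handed substrate and right-handed substrate together charged most ("none" if none brings more than 2 percentage points) (green / blue / none)
- amount of left-handed product at 1.0 h, in percent of the left-handed substrate and right-handed substrate together charged, after green

Between their second and fourth readings, the zeta run makes left-handed product at 0.162 mM min⁻¹ with left-handed substrate near 16.8 mM, and the gamma run makes it at 0.112 mM min⁻¹ near 7.63 mM, so the rate falls less than the substrate. Two resistances in series give that pattern:

rate = ceiling × substrate / (crossing level + substrate)

partner share of saturation = crossing level / (crossing level + substrate)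

The two rates give the crossing level, the left-handed substrate concentration at which partner stands at half of saturation, with the draw of the right-handed substrate folded in: 10.1 mM. The ceiling is 0.260 mM min⁻¹. In this rate law the gas crossing is the larger of the two resistances where left-handed substrate stands above that level, the reaction is the larger where it stands below, and at the level the two are equal.

Two ways lead from the last zeta reading to the asked time. The zeta slope, carried straight on, gives:

y = 22.8 %

The rate law, taken at the midpoint substrate of 12.7 mM, gives:

y = 21.3 %

They part by 1.5 percentage points, and the straight line is the one that cheats, because it keeps a rate measured at more substrate than the remaining time has. My reckoning therefore stands at 21.3 %. It puts partner at 40.7 % of saturation at 30 min. Blue doubles the ceiling and keeps the level, a factor 2, while green doubles both, a factor 1.39, which gives about 29.5 %, so blue leads.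

The forecast says 22.3 %, 40 %, blue and 29 %, holding that “gas transfer and reaction are comparably limiting”.

The flask gives 21.9 %, 37.1 %, blue and 29.8 %.

    partner + left-handed substrate → left-handed product (k = 0.0940 M⁻¹ s⁻¹)
    partner + right-handed substrate → right-handed product (k = 0.0440 M⁻¹ s⁻¹)
    left-handed substrate ⇌ achiral form (K = 0.130, k = 2.50 × 10⁻⁴ s⁻¹)
    right-handed substrate ⇌ achiral form (K = 0.130, k = 2.50 × 10⁻⁴ s⁻¹)
    gas ⇌ partner, rate k5*(csat - [partner]) (kL = 0.00130 s⁻¹)

At 1.00 h in this flask, partner is made 1.05 times as fast as it is used up, each step taken net, and left-handed substrate stands at 11.1 mM, where the crossing level gives a partner share of 47.6 % against 42.8 % in the flask. In the neighbour read at 4.00 h, left-handed substrate is down to 1.05 mM, below the crossing level, the same share comes to 90.6 %, and that flask holds partner at 4.35 mM, which is 85.4 % of saturation.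

The data come from a simulation from invented constants; noise was put on by code.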